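Read the rate first.

common to all: D 52 mM (held)
- midnight: J 0.15 M; run made earlier
- spring: J 0.91 M; run made earlier
- alpha: J 0.20 M; time 6.0 min
- eta: J 0.40 M; time 6.0 min
- epsilon: J 0.80 M; time 6.0 min
- zeta: J 1.5 M; time 6.0 min

| run | time / min | L / % |
|---|---|---|
| midnight | 0.500 | 21 |
| midnight | 1.00 | 42 |
| midnight | 2.50 | 95 |
| midnight | 6.00 | 97 |
| spring | 0.833 | 4 |
| spring | 2.00 | 12 |
| spring | 4.00 | 26 |
| spring | 6.00 | 39 |

(scatter of a reading: 1.5 percentage points)

- at the start none of J is in solution
- at the start none of D is in solution
- a reading or a percentage of L counts all its forms, free or not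
- the concentration of L that is asked is that of its free form alone
- "hardly changes" means that all values lie within two and a half points (for a concentration: within two and a half percent of the largest)

- [L] (only what is free in solution) at the end for alpha, eta, epsilon, zeta, in this order
- how that number moves from the first to the last of them (falls, then rises / falls all the way / rises, then falls / hardly changes / rises all the way)

- The spring run, last reading over its time, gives 0.0592 M min⁻¹. This is the arrival rate: the concentration of L, in every form, that appears per minute while J remains.
- One run may mislead, since the rate could depend on the charge of J. But the midnight run, with a charge smaller by a factor of 6.07, gives 0.0630 M min⁻¹ from its reading at 1.00 min. The scatter of one reading is worth 0.00228 M min⁻¹ on the spring rate, so the gap of 0.00380 M min⁻¹ is less than twice that. With D held, these two readings therefore fit a rate of zero order in J.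
- Over 6.0 min the arrival rate yields 0.355 M of L. Alpha's charge is less than this, so alpha finishes. Eta is too near the edge to call, at 88.7% of its charge. By this reckoning epsilon reaches 44.4% of its charge and zeta 23.7% of its own.
- An objection remains: these totals count L in all its forms, free or not, so they are not values of [L], and the readings of the midnight and spring runs give no free value. What survives is the arrival rate itself. Epsilon and zeta hold more J than the 0.355 M can use, so L should still be arriving in them at the end. If a form that is not free takes up L, their [L] should stand above alpha's.
- The forecast gives 0.195 M, 0.35 M, 0.365 M and 0.365 M, a row that rises all the way. Here it parts from this reckoning, for it chooses to “take free L as roughly total L”.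
- The flasks give 0.00340 M, 0.00340 M, 0.00512 M and 0.00487 M, a row that rises, then falls.

    J ⇌ G, rate k1*(cs1 - [G]) while solid is left; crystals form when [G] > cs1 (solubility = 0.0880 M, k = 0.0135 s⁻¹)
    G + X → L (k = 81.7 L mol⁻¹ s⁻¹)
    2 G → Z (k = 38.4 L mol⁻¹ s⁻¹)
    Q ⇌ L, rate k4*(cs4 - [L]) while solid is left; crystals form when [L] > cs4 (solubility = 3.40 mM, k = 0.633 s⁻¹)
    J + L → E (k = 0.0514 L mol⁻¹ s⁻¹)
    D ⇌ X, rate k6*(csat - [X]) (kL = 0.103 s⁻¹)

In eta, J stands at 0% at the end and [L] is 3.40 mM, the solubility 3.4 mM of the solid form Q, while epsilon, with J still at 40.4%, holds more. The arrival rate 0.0592 M min⁻¹, read from the spring run and set against the crystallisation constant 0.633 s⁻¹, gives an estimated excess of 1.56 mM over that solubility, so an estimated [L] of 4.96 mM, beside 5.12 mM in epsilon and 4.87 mM in zeta, where 64.5% of the J remains.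

Readings and results stem from a simulated flask from invented constants; the scatter is artificial.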